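A one-step world has a closed form: the logarithm of the free monomer left falls on a straight line in time. After a delay, the earlier runs come close to that world.

| flask | free monomer | initiator | remark | time |
|---|---|---|---|---|
| ash | 1.6 M (fed, over 4.0 h) | 3.5 mM | run made earlier; the fed solution adds 0.50 times the starting volume |  |
| elm | 1.6 M (fed, over 4.0 h) | 5.7 mM | run made earlier; the fed solution adds 0.50 times the starting volume |  |
| epsilon | 1.6 M (fed, over 4.0 h) | 8.0 mM | the fed solution adds 0.50 times the starting volume | 10 d |
| alpha | 1.6 M (fed, over 4.0 h) | 4.0 mM | the fed solution adds 0.50 times the starting volume | 10 d |

- ash (time / d: monomer in chains / %, free monomer / %): 0.625: 2.6, 96.4; 1.04: 9.0, 91.2; 2.08: 25.7, 74.0; 4.00: 52.6, 48.3; 8.00: 83.0, 17.0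
- elm (time / d: monomer in chains / %, free monomer / %): 1.25: 17.5, 82.0; 3.00: 54.8, 44.6; 4.00: 67.8, 30.1; 6.00: 85.5, 13.6; 8.00: 94.2, 6.5

(each reading ± 0.5 percentage points)

- every charge counts on the volume at the start, and the solution that is fed holds the whole dose
- the average divides the monomer in chains by the number of chains begun, living and dead together
- the earlier runs were read with a standard deviation of 0.5 percentage points
- the earlier runs do not show the number of chains; that part of a forecast is a guess

* which of the two ends with the longer chains by the average number of monomer units in a chain (chains begun, living or dead) ("neither" if they lie within 10 %) (epsilon / alpha / neither)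
* average number of monomer units in a chain (chains begun, living or dead) at the end, epsilon
* average number of monomer units in a chain (chains begun, living or dead) at the end, alpha

From 4.00 d to 8.00 d the ash run falls with a slope of 0.261 /d. From 4.00 d to 8.00 d the elm run falls with 0.383 /d. Each slope over its initiator charge, averaged across the two runs, reads 2.95 /M/h: the growth constant per initiator charged, a pseudo-first-order constant once multiplied by the charge. Ash, elm, epsilon and alpha have the same feed, so the constant is carried over to epsilon and alpha.

The times form a ladder. The straight lines, traced back, put the delay at 1.04 d. The feed ends earlier, at 0.17 d, shorter than that delay. Next comes the growth time, one over constant times charge: 1.76 d for epsilon and 3.53 d for alpha, each longer than the delay. The time allowed, 10 d, is longer than either.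

Integrating the rate from the end of the delay, the reckoning here leaves 0.620 % of the free monomer in epsilon and 7.88 % in alpha. The runs do not show chains, so one chain per initiator is a guess. It gives 199 for epsilon and 368 for alpha, which is longer.

The forecast names alpha, with 195 for epsilon and 368 for alpha, on the same guess: “I guess one chain per initiator”. Its epsilon figure lies slightly below the reckoning here.

The flask gives alpha, with 265 for epsilon and 439 for alpha.

    free monomer + initiator → living end + monomer in chains (k = 0.0310 /M/h)
    free monomer + living end → monomer in chains + living end, rate k2*[living end]*[free monomer] (k = 5.30 /M/h)
    initiator + monomer in chains → spent initiator (k = 0.0340 /M/h)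

Alpha holds 7.8 % of its free monomer at 10.0 d, against the 7.88 % reckoned, and the parting lies in the number of chains. At 3.19 d the initiator in alpha has a half-life of 1.6 d by the step that begins a chain and 1.7 d by the step with monomer in chains that makes spent initiator, and at 10.0 d alpha holds 0.00224 M of living end, less than the 2.67 mM of initiator charged, counted on the final volume, beside spent initiator at 0.0401 % of the free monomer charged.

For a flask like alpha with 2.40 mM of initiator, the growth constant leaves 21.8 % of the free monomer, and one chain per initiator gives 522. The computed flask holds 20 % and gives 599.

The runs are calculated with constants of no real substance, and the scatter is random.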